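## Structural features

The target 21 is a (3R)-isoflavanone: a chroman-4-one (benzene ring A fused to the dihydropyranone ring C) carrying at C3 a 2,4-dihydroxyphenyl ring B, with a hydroxyl at C7 of ring A and an (E)-geranyl chain at C5' of ring B, ortho to the 4'-hydroxyl. C3 is the only stereocentre; it is benzylic and α to the C4 ketone, has no neighbouring stereocentre to relay from, and epimerises through the enol under acid or base. The fragile parts are this C3–H, the two trisubstituted alkenes of the geranyl chain (which cyclise onto the neighbouring phenol under acid and are attacked by carbenes and by electrophilic chlorine) and the three electron-rich phenols. The real difficulty is one of order: C3 has to be set late by a reagent and then meet only near-neutral conditions, and the geranyl chain has to arrive after all carbene and hypochlorite chemistry and must never meet strong acid. The key step uses the fact that C3, with ring B attached, is a single carbon between C2 and C4 of ring C; taking it out joins C2 to C4 and leaves O1–C2–C4–C4a–C8a, the five-membered ring of a 6-oxygenated benzofuran-3-one. Ring C can therefore be made by pushing an aryl-bearing carbon into the enol-ether C2=C3 bond of that benzofuranone, which gives the flat isoflavone; its C2=C3–C4=O system is what a hydrogen-transfer catalyst needs to set C3 with dynamic kinetic resolution. A bromine at C5' holds the place of the geranyl chain through the oxidising and carbene steps.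

## Logic of the disconnections

21 ⇒ 20. The three phenolic O–H bonds are traced back to O–Si bonds. The phenols must be masked during the oxidation at C4 and the organometallic step. Triisopropylsilyl ethers are chosen because they leave with buffered fluoride, which should spare both C3 and the ortho-geranyl phenol, whereas acetal protection would force an acidic last step. The skeleton is unchanged; the demand on the forward step is a near-neutral medium.

20 ⇒ 19. The C4=O bond is taken back to C4–OH. The carbinol is what the asymmetric reduction delivers, and it removes the only electrophilic carbon, which is what allows an aryl-metal in the step before. The forward oxidation must run without base so that C3–H is not exchanged.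

19 ⇒ 15 + 16. The C5'–C1'' bond between ring B and the chain is cut. 16 is a commercial electrophile with the E double bond in place, so its natural partner is an aryl nucleophile made from the C5'–Br bond of 15 (through 17 and 18). No tin reagent has to be prepared from 16, and a π-allyl palladium intermediate that could scramble the double bond is avoided. The demand is that the exchange is run cold and that substitution occurs at the primary carbon; this is also why the reduction is placed before the chain is attached.

15 ⇒ 13. The hydrogens at C2, C3 and C4 are removed, which gives the flat, achiral 13. Both stereocentres of 15 come from one catalyst in one operation through 14. The forward step needs the epimerisation of 14 at C3 to be faster than its reduction, and needs the (R,R) ligand.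

13 ⇒ 9 + 7. The C2–C3 and C3–C4 bonds are cut; this is the key disconnection. Ring C shrinks to the five-membered ring of 9, and ring B with its one extra carbon becomes 7. The gain is two fragments of similar size, each a few steps from commercial material, and no stereochemistry to control. The forward step requires that 10 adds to the enol-ether bond of 9 and nowhere else, that 11 opens, and that 12 loses its silyl group. Ring B must therefore carry nothing a carbene can attack: bromine and not the geranyl chain, and silyl ethers and not an acetal, whose O–CH2–O hydrogens ortho to the carbene carbon would sit in a 1,5 relation for C–H insertion.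

9 ⇒ 8. Two O–Si bonds are cut, that of the phenol and that of the enol. One reagent forms both, so the branch is a single step.

7 ⇒ 5 ⇒ 3 ⇒ 2 ⇒ 1. The N=N and C–Cl bonds of the three-membered ring of 7 go back to 5 (through 6); the C–N bond of 5 goes back to the nitrile carbon of 3 (through 4); the O–Si bonds of 3 to 2; the C5–Br bond of 2 to 1. Each cut removes one functional group. The demands are regioselective bromination at C5 and silyl ethers that survive aqueous hypochlorite for the short time of the oxidation.

## Other disconnections considered

Alternative 1: The cut is C4–C4a. In the forward sense the acid chloride A2, whose stereocentre would come from desymmetrisation of the prochiral diol A3, acylates its own aryloxy ring para to the silyloxy group (intramolecular Friedel–Crafts acylation) to give A1.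
- In its favour: the stereocentre is made early by a dependable type of reaction and is carried as a defined centre. The site of acylation is activated by both oxygens and closes a six-membered ring. A1 is already at the ketone oxidation level; it is the (3R) form of intermediate 14 of the chosen route. No untested reaction is needed.
- Against it: A2 is an α-aryl acid chloride with a β-aryloxy group, so enolisation or ketene formation would erode C3 and elimination of the phenoxide would give an atropic acid derivative. The Lewis acid threatens the three aryl silyl ethers. The chain then has to be attached to an enolisable ketone, which rules out an aryl-metal and leaves palladium chemistry on an epimerisable substrate.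
- Comparison: on precedent and on oxidation-state economy (two steps from A1 to the target against four from 13) this alternative is the better plan. On mechanism the chosen plan is safer, because its racemisation is productive (it feeds the resolution of 14), while here every racemisation is a loss. The count before ring closure (building A3, desymmetrisation, etherification, oxidation, chlorination) is at least that of the six steps to 13, so the totals should be similar.

Alternative 2: The cut is O1–C8a. In the forward sense the primary alcohol of A5, an open chain whose two stereocentres come from an auxiliary-controlled aldol reaction, is coupled with the ortho aryl bromide under CuI (monovalent copper), 3,4,7,8-tetramethyl-1,10-phenanthroline and Cs2CO3 to close the oxygen ring and give A4.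
- In its favour: the geranyl chain can be present from the start, since nothing in the sequence attacks alkenes; this is better than the chosen plan, which needs a bromine placeholder and a separate chain attachment. The sense of induction is predictable and can be checked before ring closure. C3 is not α to a carbonyl at this stage, so the hot basic coupling cannot epimerise it.
- Against it: attachment and reductive removal of a stoichiometric auxiliary, protection of the secondary alcohol, the coupling, desilylation, oxidation and deprotection make a long linear sequence on top of a ring-B arylacetic acid that itself takes several steps. A4 still needs the same late oxidation as 19. Its acetal groups would have to come off with acid beside the geranyl phenol and the enolisable C3, although that is a matter of protecting groups and not of the cut.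
- Comparison: on precedent and on carrying the chain early this alternative is the stronger; on the final oxidation it is equal; on step count and convergence the chosen plan is shorter.

Alternative 3: The cuts are C4–C4a and O1–C2. In the forward sense the dianion made from bromophenol A8 attacks the Weinreb amide A7, and on work-up the free phenol adds to the methylene end of the resulting aryl vinyl ketone (oxa-Michael addition, 6-endo) to give racemic A6.
- In its favour: two bonds and ring C are formed in one operation from two simple pieces, the chain is carried through, and only known reaction types are used. In convergence it is the equal of the chosen plan, and in precedent the better.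
- Against it: A6 is racemic, so the same reduction with dynamic kinetic resolution and the same re-oxidation would still be needed, and nothing is saved after the ring is made. The aryllithium may add in conjugate fashion to the acrylamide, and atropic derivatives polymerise easily. The mixed acetal and silyl protection again ends in an acidic step.
- Comparison: the two plans are equal in how C3 would be controlled and similar in length. The chosen key step has the advantage of neutral, non-basic conditions and of a flat, robust product 13; this alternative has the advantage of not depending on an unproven reaction.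

Key step: step 6

Assumption: 1, 8 and 16 are taken as commercial; chromanone atoms are numbered O1 to C8a, ring B atoms carry primes, and the geranyl chain is the (2E)-3,7-dimethylocta-2,6-dienyl group.

## Route

Step 1
Reactants: 1 2,4-dihydroxybenzonitrile
Product: 2 5-bromo-2,4-dihydroxybenzonitrile
Conditions: NBS (1.0 equiv), MeCN, −20 → 0 °C
Reagents that add atoms: N-bromosuccinimide, O=C1CCC(=O)N1Br
Why: Electrophilic aromatic bromination; C5 is para to the 2-hydroxyl and ortho to the 4-hydroxyl and is less crowded than C3 between the two oxygens, so one equivalent at low temperature should give the 5-bromide.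

Step 2
Reactants: 2 5-bromo-2,4-dihydroxybenzonitrile
Product: 3 5-bromo-2,4-bis(triisopropylsilyloxy)benzonitrile
Conditions: TIPSCl (2.5 equiv), imidazole (5 equiv), DMF, rt → 40 °C
Reagents that add atoms: chlorotriisopropylsilane, CC(C)[Si](Cl)(C(C)C)C(C)C
Why: Imidazole-promoted silyl ether formation on both phenols; the triisopropylsilyl group offers no activated C–H bond to the later carbene, is less electron-releasing and more base-stable than an alkyl or acetal ether, shields C3 of the arene, and leaves under buffered fluoride at the end.

Step 3
Reactants: 3 5-bromo-2,4-bis(triisopropylsilyloxy)benzonitrile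
Product: 5 5-bromo-2,4-bis(triisopropylsilyloxy)benzamidinium chloride, via lithium N,N'-bis(trimethylsilyl)amidinate 4 (not isolated)
Conditions: LiN(SiMe3)2 (1.3 equiv), THF, 0 °C → rt; then HCl (4 M in dioxane), 0 °C
Reagents that add atoms: lithium bis(trimethylsilyl)amide, C[Si](C)(C)N([Li])[Si](C)(C)C; hydrogen chloride, Cl
Why: Amidine synthesis from a nitrile: the silylamide adds to the C≡N bond and a 1,3-silyl shift gives 4; anhydrous HCl cleaves the labile N–Si bonds, leaves the hindered aryl O–Si bonds, and precipitates the amidinium salt.

Step 4
Reactants: 5 5-bromo-2,4-bis(triisopropylsilyloxy)benzamidinium chloride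
Product: 7 3-[5-bromo-2,4-bis(triisopropylsilyloxy)phenyl]-3-chloro-3H-diazirine, via N,N'-dichloroamidine 6 (not isolated)
Conditions: NaOCl (aq, 3 equiv), LiCl, DMSO/hexane, 0 °C → rt, 30 min, dark; hexane layer dried cold and used at once
Reagents that add atoms: sodium hypochlorite, [Na+].[O-]Cl; lithium chloride (chloride pool), [Li+].[Cl-]
Why: Graham oxidation: twofold N-chlorination to 6, base-induced N–N bond formation and return of chloride to carbon give the 3-chloro-3H-diazirine. The lipophilic product passes into hexane as it forms and so spends little time with hydroxide, and the bulky silyl ethers flank C3 of the arene against ring chlorination.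

Step 5
Reactants: 8 6-hydroxybenzofuran-3(2H)-one
Product: 9 3,6-bis(triisopropylsilyloxy)-1-benzofuran
Conditions: TIPSOTf (2.3 equiv), Et3N (3 equiv), CH2Cl2, 0 °C → rt
Reagents that add atoms: triisopropylsilyl trifluoromethanesulfonate, CC(C)[Si](OS(=O)(=O)C(F)(F)F)(C(C)C)C(C)C
Why: Soft enolisation and O-silylation: the silyl triflate caps the phenol and the enol oxygen of the easily enolised benzofuranone, and O-silylation at C3 is favoured because it gives the aromatic benzofuran.

Step 6
Reactants: 9 3,6-bis(triisopropylsilyloxy)-1-benzofuran; 7 3-[5-bromo-2,4-bis(triisopropylsilyloxy)phenyl]-3-chloro-3H-diazirine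
Product: 13 3-[5-bromo-2,4-bis(triisopropylsilyloxy)phenyl]-7-(triisopropylsilyloxy)-4H-chromen-4-one, via arylchlorocarbene 10 (not isolated), via chlorocyclopropane 11 (not isolated), via 4-silyloxybenzopyrylium chloride 12 (not isolated)
Conditions: 7 (1.0 equiv) added over 4 h to 9 (2.0 equiv), Na2CO3, MeCN/ClCH2CH2Cl (1:1), 50 °C, dark; then 60 °C, 2 h; aq NaHCO3
Reagents that add atoms: none
Why: Proposed new method: thermal loss of N2 from 7 gives the singlet arylchlorocarbene 10, an electrophile that should add to the most electron-rich π bond present, the C2=C3 enol-ether bond of 9, in an asynchronous [2+1] addition that begins at the unhindered C2. In the chlorocyclopropane 11 the C–Cl bond ionises while the former furan C2–C3 bond opens in a disrotatory two-electron electrocyclic process, so the five-membered ring grows to six and the 4-silyloxybenzopyrylium chloride 12 results, stabilised by O1 and by the silyloxy oxygen. Chloride then removes the silyl group, which on a pyrylium oxygen is as electrophilic as in a silyl triflate, and the chromen-4-one 13 is released. The closest known reaction types are the dihalocarbene ring expansion of cyclic silyl enol ethers to 2-halo enones and the carbon-atom insertion of arylchlorodiazirines into indoles and indenes (Ciamician–Dennstedt type); an arylchlorocarbene with a heteroaryl silyl enol ether is the untested combination. Ring C is thus not closed by a cyclisation but made by cyclopropanation followed by electrocyclic ring enlargement, which is why the new carbon can only end between the former C2 and C3. No stereocentre remains in 13; those of 11 are transient, the endo-chloride being expected to open by the concerted path and the exo-chloride after ionisation to a cyclopropyl cation stabilised by the oxygenated aryl group. The selectivity needed is for the enol ether over the three arenes and over self-reaction of the carbene: the first rests on the nucleophilicity of the silyl enol ether, the second on slow addition of 7 to an excess of 9, and intramolecular C–H insertion is discouraged because the ortho oxygen carries a silyl group and not an acetal.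

Step 7
Reactants: 13 3-[5-bromo-2,4-bis(triisopropylsilyloxy)phenyl]-7-(triisopropylsilyloxy)-4H-chromen-4-one
Product: 15 (3R,4R)-3-[5-bromo-2,4-bis(triisopropylsilyloxy)phenyl]-7-(triisopropylsilyloxy)chroman-4-ol (cis), via racemic chroman-4-one 14 (not isolated)
Conditions: RuCl(p-cymene)[(R,R)-TsDPEN] (5 mol %), HCO2H/Et3N (5:2), EtOAc, 40 °C
Reagents that add atoms: none
Why: Noyori-type asymmetric transfer hydrogenation cascade with dynamic kinetic resolution: Ru–H first reduces the chromone C2=C3 bond in conjugate fashion to 14, whose C3 epimerises through the enol under Et3N, and the catalyst then reduces the faster-reacting (3R) ketone to the carbinol cis to the aryl group. By the usual model for aryl ketones the (R,R) ligand gives the (R) benzylic alcohol when the fused arene outranks C3, so C4 is set as R by the catalyst and C3 as R by the cis preference of the resolution; the (R,R) enantiomer is therefore the correct one for the (3R) target.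

Step 8
Reactants: 15 (3R,4R)-3-[5-bromo-2,4-bis(triisopropylsilyloxy)phenyl]-7-(triisopropylsilyloxy)chroman-4-ol; 16 geranyl bromide, (2E)-1-bromo-3,7-dimethylocta-2,6-diene
Product: 19 (3R,4R)-3-{5-[(2E)-3,7-dimethylocta-2,6-dien-1-yl]-2,4-bis(triisopropylsilyloxy)phenyl}-7-(triisopropylsilyloxy)chroman-4-ol, via dilithio intermediate 17 (not isolated), via arylcopper intermediate 18 (not isolated)
Conditions: t-BuLi (3.1 equiv), THF, −78 °C; CuBr·SMe2 (1.1 equiv), −78 → −40 °C; 16 (1.5 equiv), −40 → 0 °C; aq NH4Cl
Reagents that add atoms: none
Why: Deprotonation of the hydroxyl and bromine–lithium exchange at −78 °C give 17, which is moved at once to monovalent copper (18) to forestall silyl migration from oxygen to the metalated carbon. The arylcopper then displaces bromide at the primary carbon of 16 (copper-mediated allylic substitution), which keeps the E double bond and leaves C3 and C4 untouched; an aryl-metal is possible only because no carbonyl group is present at this stage.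

Step 9
Reactants: 19 (3R,4R)-3-{5-[(2E)-3,7-dimethylocta-2,6-dien-1-yl]-2,4-bis(triisopropylsilyloxy)phenyl}-7-(triisopropylsilyloxy)chroman-4-ol
Product: 20 (3R)-3-{5-[(2E)-3,7-dimethylocta-2,6-dien-1-yl]-2,4-bis(triisopropylsilyloxy)phenyl}-7-(triisopropylsilyloxy)chroman-4-one
Conditions: Dess–Martin periodinane (1.2 equiv), CH2Cl2, 0 °C → rt; brief cold aq Na2S2O3/NaHCO3 wash
Reagents that add atoms: none
Why: Dess–Martin oxidation of the secondary benzylic alcohol under nearly neutral conditions; no base is present during the reaction, so C3–H next to the new ketone should not exchange, and the (3R) centre is kept while the C4 centre is removed.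

Step 10
Reactants: 20 (3R)-3-{5-[(2E)-3,7-dimethylocta-2,6-dien-1-yl]-2,4-bis(triisopropylsilyloxy)phenyl}-7-(triisopropylsilyloxy)chroman-4-one
Product: 21 (3R)-3-{5-[(2E)-3,7-dimethylocta-2,6-dien-1-yl]-2,4-dihydroxyphenyl}-7-hydroxychroman-4-one
Conditions: TBAF (3.5 equiv), AcOH (4 equiv), THF, 0 °C
Reagents that add atoms: none
Why: Fluoride-induced cleavage of the three aryl silyl ethers; acetic acid keeps the liberated phenols protonated and the medium near neutral, so neither the enolisable C3 centre nor the acid-sensitive ortho-geranyl phenol should suffer.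

## Compound list

1 | 2,4-dihydroxybenzonitrile | N#Cc1ccc(O)cc1O | starting material
2 | 5-bromo-2,4-dihydroxybenzonitrile | N#Cc1cc(Br)c(O)cc1O | intermediate
3 | 5-bromo-2,4-bis(triisopropylsilyloxy)benzonitrile | N#Cc1cc(Br)c(O[Si](C(C)C)(C(C)C)C(C)C)cc1O[Si](C(C)C)(C(C)C)C(C)C | intermediate
4 | lithium N,N'-bis(trimethylsilyl)-5-bromo-2,4-bis(triisopropylsilyloxy)benzamidinate | [Li]N([Si](C)(C)C)C(=N[Si](C)(C)C)c1cc(Br)c(O[Si](C(C)C)(C(C)C)C(C)C)cc1O[Si](C(C)C)(C(C)C)C(C)C | intermediate (not isolated)
5 | 5-bromo-2,4-bis(triisopropylsilyloxy)benzamidinium chloride | [Cl-].NC(=[NH2+])c1cc(Br)c(O[Si](C(C)C)(C(C)C)C(C)C)cc1O[Si](C(C)C)(C(C)C)C(C)C | intermediate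
6 | N,N'-dichloro-5-bromo-2,4-bis(triisopropylsilyloxy)benzamidine | ClN=C(NCl)c1cc(Br)c(O[Si](C(C)C)(C(C)C)C(C)C)cc1O[Si](C(C)C)(C(C)C)C(C)C | intermediate (not isolated)
7 | 3-[5-bromo-2,4-bis(triisopropylsilyloxy)phenyl]-3-chloro-3H-diazirine | ClC1(N=N1)c1cc(Br)c(O[Si](C(C)C)(C(C)C)C(C)C)cc1O[Si](C(C)C)(C(C)C)C(C)C | intermediate
8 | 6-hydroxybenzofuran-3(2H)-one | O=C1COc2cc(O)ccc12 | starting material
9 | 3,6-bis(triisopropylsilyloxy)-1-benzofuran | CC(C)[Si](Oc1ccc2c(O[Si](C(C)C)(C(C)C)C(C)C)coc2c1)(C(C)C)C(C)C | intermediate
10 | [5-bromo-2,4-bis(triisopropylsilyloxy)phenyl]chlorocarbene | Cl[C]c1cc(Br)c(O[Si](C(C)C)(C(C)C)C(C)C)cc1O[Si](C(C)C)(C(C)C)C(C)C | intermediate (not isolated)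
11 | 1-[5-bromo-2,4-bis(triisopropylsilyloxy)phenyl]-1-chloro-5,6b-bis(triisopropylsilyloxy)-1a,6b-dihydro-1H-cyclopropa[b]benzofuran (racemic, both epimers at the chlorine-bearing carbon) | ClC1(c2cc(Br)c(O[Si](C(C)C)(C(C)C)C(C)C)cc2O[Si](C(C)C)(C(C)C)C(C)C)C2Oc3cc(O[Si](C(C)C)(C(C)C)C(C)C)ccc3C12O[Si](C(C)C)(C(C)C)C(C)C | intermediate (not isolated)
12 | 3-[5-bromo-2,4-bis(triisopropylsilyloxy)phenyl]-4,7-bis(triisopropylsilyloxy)chromenylium chloride | [Cl-].CC(C)[Si](Oc1ccc2c(O[Si](C(C)C)(C(C)C)C(C)C)c(-c3cc(Br)c(O[Si](C(C)C)(C(C)C)C(C)C)cc3O[Si](C(C)C)(C(C)C)C(C)C)c[o+]c2c1)(C(C)C)C(C)C | intermediate (not isolated)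
13 | 3-[5-bromo-2,4-bis(triisopropylsilyloxy)phenyl]-7-(triisopropylsilyloxy)-4H-chromen-4-one | O=c1c(-c2cc(Br)c(O[Si](C(C)C)(C(C)C)C(C)C)cc2O[Si](C(C)C)(C(C)C)C(C)C)coc2cc(O[Si](C(C)C)(C(C)C)C(C)C)ccc12 | intermediate
14 | rac-3-[5-bromo-2,4-bis(triisopropylsilyloxy)phenyl]-7-(triisopropylsilyloxy)chroman-4-one | O=C1C(c2cc(Br)c(O[Si](C(C)C)(C(C)C)C(C)C)cc2O[Si](C(C)C)(C(C)C)C(C)C)COc2cc(O[Si](C(C)C)(C(C)C)C(C)C)ccc12 | intermediate (not isolated)
15 | (3R,4R)-3-[5-bromo-2,4-bis(triisopropylsilyloxy)phenyl]-7-(triisopropylsilyloxy)chroman-4-ol | Brc1cc([C@@H]2COc3cc(O[Si](C(C)C)(C(C)C)C(C)C)ccc3[C@@H]2O)c(O[Si](C(C)C)(C(C)C)C(C)C)cc1O[Si](C(C)C)(C(C)C)C(C)C | intermediate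
16 | geranyl bromide, (2E)-1-bromo-3,7-dimethylocta-2,6-diene | CC(C)=CCC/C(C)=C/CBr | starting material
17 | lithium (3R,4R)-3-[5-lithio-2,4-bis(triisopropylsilyloxy)phenyl]-7-(triisopropylsilyloxy)chroman-4-olate | [Li]c1cc([C@@H]2COc3cc(O[Si](C(C)C)(C(C)C)C(C)C)ccc3[C@@H]2O[Li])c(O[Si](C(C)C)(C(C)C)C(C)C)cc1O[Si](C(C)C)(C(C)C)C(C)C | intermediate (not isolated)
18 | lithium (3R,4R)-3-[5-cuprio-2,4-bis(triisopropylsilyloxy)phenyl]-7-(triisopropylsilyloxy)chroman-4-olate | [Cu]c1cc([C@@H]2COc3cc(O[Si](C(C)C)(C(C)C)C(C)C)ccc3[C@@H]2O[Li])c(O[Si](C(C)C)(C(C)C)C(C)C)cc1O[Si](C(C)C)(C(C)C)C(C)C | intermediate (not isolated)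
19 | (3R,4R)-3-{5-[(2E)-3,7-dimethylocta-2,6-dien-1-yl]-2,4-bis(triisopropylsilyloxy)phenyl}-7-(triisopropylsilyloxy)chroman-4-ol | CC(C)=CCC/C(C)=C/Cc1cc([C@@H]2COc3cc(O[Si](C(C)C)(C(C)C)C(C)C)ccc3[C@@H]2O)c(O[Si](C(C)C)(C(C)C)C(C)C)cc1O[Si](C(C)C)(C(C)C)C(C)C | intermediate
20 | (3R)-3-{5-[(2E)-3,7-dimethylocta-2,6-dien-1-yl]-2,4-bis(triisopropylsilyloxy)phenyl}-7-(triisopropylsilyloxy)chroman-4-one | CC(C)=CCC/C(C)=C/Cc1cc([C@@H]2COc3cc(O[Si](C(C)C)(C(C)C)C(C)C)ccc3C2=O)c(O[Si](C(C)C)(C(C)C)C(C)C)cc1O[Si](C(C)C)(C(C)C)C(C)C | intermediate
21 | (3R)-3-{5-[(2E)-3,7-dimethylocta-2,6-dien-1-yl]-2,4-dihydroxyphenyl}-7-hydroxychroman-4-one | CC(C)=CCC/C(C)=C/Cc1cc([C@@H]2COc3cc(O)ccc3C2=O)c(O)cc1O | target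

## Step count and least certain steps

Total: 10 steps. Longest linear sequence: 9 steps (steps 1, 2, 3, 4, 6, 7, 8, 9, 10); the other branch is step 5 alone.

The key step, step 6, is the least certain, since it has no direct precedent. Three processes could defeat it: consumption of the carbene by its own precursor (azine formation) or by insertion before it meets the enol ether; ionisation of the electron-rich diazirine without carbene formation; and stalling at the cyclopropane stage if the epimer with chloride on the exo face does not ionise.
- Fallback with known chemistry, setting out from 9 and returning at 13: dibromocarbene (CHBr3, KOt-Bu, hexane, −30 °C → rt) should add to the enol ether, and ring enlargement with loss of the silyl bromide should give 3-bromo-7-(triisopropylsilyloxy)-4H-chromen-4-one F1. This is the established halocarbene expansion of cyclic silyl enol ethers.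
- Ring B would be brought in by Suzuki–Miyaura coupling (Pd(PPh3)4, K3PO4, dioxane/H2O, 60 °C) with 2-[5-bromo-2,4-bis(triisopropylsilyloxy)phenyl]-4,4,5,5-tetramethyl-1,3,2-dioxaborolane F4.
- F4 would be made from commercial 4,6-dibromobenzene-1,3-diol F2 by silylation to 1,5-dibromo-2,4-bis(triisopropylsilyloxy)benzene F3, then a single bromine–lithium exchange (n-BuLi, −78 °C) and quench with the isopropoxy pinacol borate.
- The coupling should prefer the electron-poor vinylic bromide of F1 over the hindered, electron-rich aryl bromide of F4.

Step 4 is the next concern. Hydroxide may strip the aryl silyl groups, which are activated by the ortho and para amidinium group, the arene may be chlorinated, or the donor-substituted diazirine may decompose on handling.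
- Fallback, setting out from 2 and returning at 13: protect as 5-bromo-2,4-bis(methoxymethoxy)benzonitrile F5 (MOMCl, i-Pr2NEt).
- Convert F5 to 5-bromo-2,4-bis(methoxymethoxy)benzamidinium chloride F6 (LiN(SiMe3)2; then NH4Cl, MeOH) and oxidise to 3-[5-bromo-2,4-bis(methoxymethoxy)phenyl]-3-chloro-3H-diazirine F7.
- Run the step-6 reaction with 9 to give 3-[5-bromo-2,4-bis(methoxymethoxy)phenyl]-7-(triisopropylsilyloxy)-4H-chromen-4-one F8.
- Remove the acetals at this flat, robust stage (HCl, MeOH, 40 °C) to give 3-(5-bromo-2,4-dihydroxyphenyl)-7-(triisopropylsilyloxy)-4H-chromen-4-one F9, and silylate (TIPSOTf, 2,6-lutidine) to 13.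
- This costs two steps and accepts the risk of carbene insertion into the acetal C–H bonds that the main design avoids.

Step 7 may suffer from slow conjugate reduction of the twisted, hindered chromone or from reduction of 14 outrunning its epimerisation, which would lower the cis and enantiomeric purity. Fallback, setting out from 13 and returning at 15: separate the two events, reducing the C2=C3 bond with LiBH(s-Bu)3 (THF, −78 °C) to isolated racemic 14 and then submitting 14 to the same catalyst with added base so that epimerisation is fast. This makes no compound outside the list (F0).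

Step 8 may fail through silyl migration, either from the 4'-oxygen to the metalated carbon or from the 2'-oxygen to the C4 alkoxide; through protonation of the aryl-metal, giving loss of bromine without alkylation; or through attack at the tertiary end of the allyl unit.
- Fallback, setting out from 13 and returning at 19: prepare tributyl[(2E)-3,7-dimethylocta-2,6-dien-1-yl]stannane F10 from 16 and Bu3SnLi.
- Couple it with 13 under Stille conditions (Pd(PPh3)4, toluene, 100 °C) to give 3-{5-[(2E)-3,7-dimethylocta-2,6-dien-1-yl]-2,4-bis(triisopropylsilyloxy)phenyl}-7-(triisopropylsilyloxy)-4H-chromen-4-one F11.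
- Submit F11 to the cascade of step 7, which should give 19 directly.
- It is second choice because the π-allyl palladium intermediate can transpose the allyl unit or isomerise the double bond and because tin residues must be removed.

Further compounds

F1 | step 6 | 3-bromo-7-(triisopropylsilyloxy)-4H-chromen-4-one | O=c1c(Br)coc2cc(O[Si](C(C)C)(C(C)C)C(C)C)ccc12
F2 | step 6 | 4,6-dibromobenzene-1,3-diol | Oc1cc(O)c(Br)cc1Br
F3 | step 6 | 1,5-dibromo-2,4-bis(triisopropylsilyloxy)benzene | Brc1cc(Br)c(O[Si](C(C)C)(C(C)C)C(C)C)cc1O[Si](C(C)C)(C(C)C)C(C)C
F4 | step 6 | 2-[5-bromo-2,4-bis(triisopropylsilyloxy)phenyl]-4,4,5,5-tetramethyl-1,3,2-dioxaborolane | CC1(C)OB(OC1(C)C)c1cc(Br)c(O[Si](C(C)C)(C(C)C)C(C)C)cc1O[Si](C(C)C)(C(C)C)C(C)C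
F5 | step 4 | 5-bromo-2,4-bis(methoxymethoxy)benzonitrile | COCOc1cc(OCOC)c(Br)cc1C#N
F6 | step 4 | 5-bromo-2,4-bis(methoxymethoxy)benzamidinium chloride | [Cl-].COCOc1cc(OCOC)c(Br)cc1C(N)=[NH2+]
F7 | step 4 | 3-[5-bromo-2,4-bis(methoxymethoxy)phenyl]-3-chloro-3H-diazirine | COCOc1cc(OCOC)c(Br)cc1C1(Cl)N=N1
F8 | step 4 | 3-[5-bromo-2,4-bis(methoxymethoxy)phenyl]-7-(triisopropylsilyloxy)-4H-chromen-4-one | COCOc1cc(OCOC)c(Br)cc1-c1coc2cc(O[Si](C(C)C)(C(C)C)C(C)C)ccc2c1=O
F9 | step 4 | 3-(5-bromo-2,4-dihydroxyphenyl)-7-(triisopropylsilyloxy)-4H-chromen-4-one | Oc1cc(O)c(Br)cc1-c1coc2cc(O[Si](C(C)C)(C(C)C)C(C)C)ccc2c1=O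
F0 | step 7 | none | none
F10 | step 8 | tributyl[(2E)-3,7-dimethylocta-2,6-dien-1-yl]stannane | CCCC[Sn](CCCC)(CCCC)C/C=C(\C)CCC=C(C)C
F11 | step 8 | 3-{5-[(2E)-3,7-dimethylocta-2,6-dien-1-yl]-2,4-bis(triisopropylsilyloxy)phenyl}-7-(triisopropylsilyloxy)-4H-chromen-4-one | CC(C)=CCC/C(C)=C/Cc1cc(-c2coc3cc(O[Si](C(C)C)(C(C)C)C(C)C)ccc3c2=O)c(O[Si](C(C)C)(C(C)C)C(C)C)cc1O[Si](C(C)C)(C(C)C)C(C)C
A1 | alternative 1 | (3R)-3-[5-bromo-2,4-bis(triisopropylsilyloxy)phenyl]-7-(triisopropylsilyloxy)chroman-4-one | Brc1cc([C@@H]2COc3cc(O[Si](C(C)C)(C(C)C)C(C)C)ccc3C2=O)c(O[Si](C(C)C)(C(C)C)C(C)C)cc1O[Si](C(C)C)(C(C)C)C(C)C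
A2 | alternative 1 | (2R)-2-[5-bromo-2,4-bis(triisopropylsilyloxy)phenyl]-3-[3-(triisopropylsilyloxy)phenoxy]propanoyl chloride | Brc1cc([C@@H](C(Cl)=O)COc2cccc(O[Si](C(C)C)(C(C)C)C(C)C)c2)c(O[Si](C(C)C)(C(C)C)C(C)C)cc1O[Si](C(C)C)(C(C)C)C(C)C
A3 | alternative 1 | 2-[5-bromo-2,4-bis(triisopropylsilyloxy)phenyl]propane-1,3-diol | OCC(CO)c1cc(Br)c(O[Si](C(C)C)(C(C)C)C(C)C)cc1O[Si](C(C)C)(C(C)C)C(C)C
A4 | alternative 2 | (3R,4S)-4-(tert-butyldimethylsilyloxy)-3-{5-[(2E)-3,7-dimethylocta-2,6-dien-1-yl]-2,4-bis(methoxymethoxy)phenyl}-7-(methoxymethoxy)chromane | CC(C)=CCC/C(C)=C/Cc1cc([C@@H]2COc3cc(OCOC)ccc3[C@H]2O[Si](C)(C)C(C)(C)C)c(OCOC)cc1OCOC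
A5 | alternative 2 | (2R,3S)-3-[2-bromo-4-(methoxymethoxy)phenyl]-3-(tert-butyldimethylsilyloxy)-2-{5-[(2E)-3,7-dimethylocta-2,6-dien-1-yl]-2,4-bis(methoxymethoxy)phenyl}propan-1-ol | CC(C)=CCC/C(C)=C/Cc1cc([C@H](CO)[C@H](O[Si](C)(C)C(C)(C)C)c2ccc(OCOC)cc2Br)c(OCOC)cc1OCOC
A6 | alternative 3 | rac-3-{5-[(2E)-3,7-dimethylocta-2,6-dien-1-yl]-2,4-bis(methoxymethoxy)phenyl}-7-(triisopropylsilyloxy)chroman-4-one | CC(C)=CCC/C(C)=C/Cc1cc(C2COc3cc(O[Si](C(C)C)(C(C)C)C(C)C)ccc3C2=O)c(OCOC)cc1OCOC
A7 | alternative 3 | 2-{5-[(2E)-3,7-dimethylocta-2,6-dien-1-yl]-2,4-bis(methoxymethoxy)phenyl}-N-methoxy-N-methylprop-2-enamide | CC(C)=CCC/C(C)=C/Cc1cc(C(=C)C(=O)N(C)OC)c(OCOC)cc1OCOC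
A8 | alternative 3 | 2-bromo-5-(triisopropylsilyloxy)phenol | Oc1cc(O[Si](C(C)C)(C(C)C)C(C)C)ccc1Br
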